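**Closed books.** Starting material is conserved in the count: each percent charged stands as starting material left, as target or as self-condensation product, while forms held on catalyst can take at most 0.107% of the charge, in summer. The reagent is charged at 80.0% of the starting material, and on the suspected path each target takes one reagent, but self-condensation uses starting material without reagent, so the books are kept on starting material.

the same everywhere: starting material 14 mM; reagent 11.2 mM

|  | free catalyst | remark | time |
|---|---|---|---|
| Wednesday's | 0.57 µM | run made earlier |  |
| Tuesday's | 2.6 µM | run made earlier |  |
| Friday's | 11 µM | run made earlier |  |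
| dusk | 0.50 µM |  | 50 min |
| dawn | 1.5 µM |  | 50 min |
| noon | 5.0 µM |  | 50 min |
| summer | 15 µM |  | 50 min |

| run | time / min | target / % | starting material / % |
|---|---|---|---|
| Wednesday's | 3.00 | 1.2 | 95.5 |
| Wednesday's | 8.00 | 1.0 | 87.0 |
| Wednesday's | 15.0 | 2.1 | 76.4 |
| Wednesday's | 25.0 | 0 | 69.0 |
| Wednesday's | 40.0 | 0.4 | 55.7 |
| Tuesday's | 3.00 | 1.3 | 94.4 |
| Tuesday's | 5.00 | 0.9 | 89.9 |
| Tuesday's | 10.0 | 1.6 | 84.8 |
| Tuesday's | 20.0 | 1.3 | 72.7 |
| Tuesday's | 40.0 | 3.4 | 55.8 |
| Friday's | 3.00 | 2.6 | 93.8 |
| Friday's | 8.00 | 4.1 | 81.6 |
| Friday's | 15.0 | 8.3 | 72.7 |
| Friday's | 25.0 | 12.1 | 61.0 |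
| Friday's | 40.0 | 17.8 | 47.7 |

(scatter of a reading: 1 percentage point)

- in percentages every species weighs as the starting material in it: one self-condensation product counts as two
- for by-product the crystals are counted in
- as a solid, counted per litre of solution: crystals
- on the list of suspects stand: catalyst intermediate C <-> free catalyst + target; reagent + catalyst intermediate A -> catalyst intermediate B; 2 starting material -> self-condensation product; catalyst intermediate B <-> by-product + catalyst intermediate C; starting material + free catalyst <-> catalyst intermediate A; crystals <-> by-product
- "hardly changes" means that all values lie within two and a half points (for a concentration: within two and a half percent of the largest)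

- amount of target at the end, in percent of the starting material charged for dusk, dawn, noon, summer, in this order
- the course of these numbers from the first flask to the last (falls, then rises / rises, then falls / falls all the way / hardly changes / rises all the way)

**Friday's ledger.** At 40.0 min, Friday's run reads starting material 47.7% and target 17.8%, so self-condensation product stands by difference at 34.5%. By that reading, target has taken 22.3% of the reagent's charge in Friday's run. Dividing the rate of the target entry by the rate of the self-condensation entry removes time. The result is ρ, a selectivity factor: starting material gained as target per starting material sent to self-condensation. Friday's reading is 0.516, and at 15.0 min it was 0.437. Taking ρ as proportional to catalyst is rough: Tuesday's reads 0.0833 at 40.0 min, and scaling Friday's gives 0.122.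

**The clock.** Wednesday's flask, with target 0.4% at 40.0 min, times the second-order loss. Writing a for the fraction of starting material left, κ = (1/a − 1) scaled to 50 min reads 0.994. With both exits taken as second order in starting material, a = 1/(1 + (1 + ρ)κ), and target is the part ρ/(1 + ρ) of what has gone.

**The reckoning.** Scaling ρ to each charge gives target of 1.16% at dusk, 3.39% at dawn, 10.5% at noon and 26.0% in summer, rising all the way. Summer's reckoned entry takes 32.5% of the reagent's charge.

**The forecast.** The forecast gives 0.9%, 2.7%, 9% and 27%, course rises all the way, holding that “More catalyst only diverts more starting material from self-condensation”.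

**The flasks.** Target ends at 1.03%, 3.05%, 9.75% and 26.0%: rises all the way.

    catalyst intermediate C ⇌ free catalyst + target (K = 0.0450 M, k = 0.500 s⁻¹)
    reagent + catalyst intermediate A → catalyst intermediate B (k = 34.0 M⁻¹ s⁻¹)
    2 starting material → self-condensation product (k = 0.0110 M⁻¹ s⁻¹)
    catalyst intermediate B ⇌ by-product + catalyst intermediate C (K = 0.550 M, k = 0.690 s⁻¹)
    starting material + free catalyst ⇌ catalyst intermediate A (K = 180 M⁻¹, k = 37.0 M⁻¹ s⁻¹)
    crystals ⇌ by-product, rate k6*(cs6 - [by-product]) while solid is left; crystals form when [by-product] > cs6 (solubility = 7.90 mM, k = 0.0110 s⁻¹)

**Second use.** Summer's flask holds target 26.0% beside self-condensation product 37.2%, a ratio of 0.699 against ρ reckoned at 0.704. Noon's flask, with target 9.75% and self-condensation product 44.0%, gives a ratio of 0.222 against ρ scaled to 0.235.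

The numbers in the tables were computed from invented constants, and the scatter is random.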